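**Retrosynthetic overview**
- Azimine ⇒ removal of two N-benzyloxycarbonyl groups ⇒ head-to-tail macrodilactonisation of two molecules of N-protected azimic acid; the 22-membered ring is formed last.
- N-protected azimic acid ⇒ all-cis 2,3,6-trisubstituted piperidine ⇒ face-selective hydrogenation of a 2,3,6-trisubstituted pyridine, which sets all three stereocentres at once; the enantiomer is then selected by crystallisation with a resolving acid.
- Pyridine acid ⇒ key C6–side-chain bond by Minisci radical alkylation of 2-methylpyridin-3-ol with the 5-carboxypentyl radical released by ring-opening of cyclohexanone hydroperoxide; cyclohexanone delivers the whole chain, CO2H included.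
- Ring order: the pyridine ring is bought, the piperidine ring comes from its saturation, the macrocycle is closed last.

Assumption: in step 2 the less soluble camphorsulfonate is taken to be the one formed by the wanted (2R,5S,6S) amino acid; the enantiomer of the sulfonic acid that delivers this salt is fixed in a first screen.

**Step 1**
Reactants: 1 2-methylpyridin-3-ol; 2 cyclohexanone
Product: 4 6-(5-hydroxy-6-methylpyridin-2-yl)hexanoic acid, via 1-hydroxycyclohexyl hydroperoxide 3 (not isolated)
Conditions: 2 (1.0 equiv), 30% aq H2O2 (1.0 equiv), 0 °C, 30 min; then added together with aq FeSO4·7H2O (0.3 equiv) over 2 h to 1 (3 equiv, excess recovered) in 2 M aq H2SO4/MeCN, 5–10 °C; adjust to pH 5, separate from the minor C4 isomer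
Reagents that add atoms: hydrogen peroxide, OO
Why: Minisci reaction, in which divalent iron cleaves the O–O bond of 3, the alkoxyl radical opens by β-scission to the nucleophilic 5-carboxypentyl radical, and this adds to the protonated pyridine at its only free α-position C6 (para to OH and unhindered, whereas C4 is flanked by OH) before trivalent iron rearomatises the adduct and returns divalent iron; no stereocentre is formed.

**Step 2**
Reactants: 4 6-(5-hydroxy-6-methylpyridin-2-yl)hexanoic acid
Product: 6 (2R,5S,6S)-2-(5-carboxypentyl)-5-hydroxy-6-methylpiperidin-1-ium camphor-10-sulfonate, via racemic all-cis azimic acid 5 (not isolated)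
Conditions: H2 (5 bar), 5% Rh/Al2O3, AcOH/H2O 1:1, 50 °C; filter, evaporate; 10-camphorsulfonic acid (0.55 equiv, using the enantiomer that gives the less soluble salt with the (2R,5S,6S) amino acid), EtOH/EtOAc, crystallise, recrystallise to constant rotation
Reagents that add atoms: 10-camphorsulfonic acid, CC1(C)C2CCC1(C(=O)C2)CS(=O)(=O)O
Why: Heterogeneous pyridine hydrogenation adds all six hydrogens from the catalyst-bound face, so methyl, hydroxyl and side chain come out all-cis and the three stereocentres are set together as the racemate, after which classical resolution by diastereomeric salt crystallisation (half-equivalent method) retains the (2R,5S,6S) enantiomer.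

**Step 3**
Reactants: 6 (2R,5S,6S)-2-(5-carboxypentyl)-5-hydroxy-6-methylpiperidin-1-ium camphor-10-sulfonate
Product: 7 6-[(2R,5S,6S)-1-(benzyloxycarbonyl)-5-hydroxy-6-methylpiperidin-2-yl]hexanoic acid
Conditions: CbzCl (1.5 equiv, in portions), 2 M aq NaOH/THF, 0 °C to rt, pH 10; then aq HCl to pH 2, EtOAc extraction
Reagents that add atoms: benzyl chloroformate, O=C(Cl)OCc1ccccc1
Why: Schotten–Baumann N-acylation, in which the amine, although hindered, outcompetes the secondary alcohol and the carboxylate in water (any mixed anhydride hydrolyses), the sulfonic acid stays in the aqueous phase, and no stereocentre is touched.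

**Step 4**
Reactants: 7 6-[(2R,5S,6S)-1-(benzyloxycarbonyl)-5-hydroxy-6-methylpiperidin-2-yl]hexanoic acid (two molecules)
Product: 10 N,N'-bis(benzyloxycarbonyl)azimine, via mixed anhydride 8 (not isolated), via open-chain ester dimer 9 (not isolated)
Conditions: 2,4,6-trichlorobenzoyl chloride (1.2 equiv), Et3N (2.5 equiv), THF, rt, 2 h; then syringe-pump addition over 8 h to DMAP (3 equiv) in toluene, 90 °C, final 5 mM
Reagents that add atoms: none
Why: Yamaguchi esterification followed by Yamaguchi macrolactonisation, where acyl transfer leaves the carbinol configuration unchanged, the monomeric lactone would be a strained bridged 11-membered ring so head-to-tail dimerisation to the 22-membered diolide dominates, and any residual minor enantiomer ends mainly in the heterochiral diolide, a diastereomer removed by chromatography.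

**Step 5**
Reactants: 10 N,N'-bis(benzyloxycarbonyl)azimine
Product: 11 azimine
Conditions: H2 (1 atm), 10% Pd/C, EtOH, rt
Reagents that add atoms: none
Why: Hydrogenolysis of the two benzyl carbamates frees both secondary amines under neutral conditions that leave the two lactones and all six stereocentres untouched.

**Compound list**
1 | 2-methylpyridin-3-ol | Cc1ncccc1O | starting material
2 | cyclohexanone | O=C1CCCCC1 | starting material
3 | 1-hydroxycyclohexyl hydroperoxide (formed in the flask, not isolated) | OOC1(O)CCCCC1 | intermediate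
4 | 6-(5-hydroxy-6-methylpyridin-2-yl)hexanoic acid | Cc1nc(CCCCCC(=O)O)ccc1O | intermediate
5 | racemic all-cis azimic acid, 6-[(2R*,5S*,6S*)-5-hydroxy-6-methylpiperidin-2-yl]hexanoic acid, methyl, hydroxyl and side chain on one face (both enantiomers written; not isolated) | C[C@@H]1N[C@H](CCCCCC(=O)O)CC[C@@H]1O.C[C@H]1N[C@@H](CCCCCC(=O)O)CC[C@H]1O | intermediate
6 | (2R,5S,6S)-2-(5-carboxypentyl)-5-hydroxy-6-methylpiperidin-1-ium camphor-10-sulfonate (resolved azimic acid salt; stereochemistry of the resolving acid not shown here or in step 2) | C[C@@H]1[NH2+][C@H](CCCCCC(=O)O)CC[C@@H]1O.CC1(C)C2CCC1(C(=O)C2)CS(=O)(=O)[O-] | intermediate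
7 | 6-[(2R,5S,6S)-1-(benzyloxycarbonyl)-5-hydroxy-6-methylpiperidin-2-yl]hexanoic acid (N-Cbz-azimic acid) | C[C@@H]1N(C(=O)OCc2ccccc2)[C@H](CCCCCC(=O)O)CC[C@@H]1O | intermediate
8 | mixed anhydride of 7 with 2,4,6-trichlorobenzoic acid (not isolated) | C[C@@H]1N(C(=O)OCc2ccccc2)[C@H](CCCCCC(=O)OC(=O)c2c(Cl)cc(Cl)cc2Cl)CC[C@@H]1O | intermediate
9 | open-chain ester dimer: the acid of one unit of 7 esterified with the ring hydroxyl of a second unit, whose own acid is still the 2,4,6-trichlorobenzoic mixed anhydride; one free hydroxyl (not isolated) | C[C@@H]1N(C(=O)OCc2ccccc2)[C@H](CCCCCC(=O)O[C@H]2CC[C@@H](CCCCCC(=O)OC(=O)c3c(Cl)cc(Cl)cc3Cl)N(C(=O)OCc3ccccc3)[C@H]2C)CC[C@@H]1O | intermediate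
10 | N,N'-bis(benzyloxycarbonyl)azimine (22-membered diolide, both piperidines all-cis) | C[C@@H]1N(C(=O)OCc4ccccc4)[C@@H]2CCCCCC(=O)O[C@H]3CC[C@@H](CCCCCC(=O)O[C@H]1CC2)N(C(=O)OCc4ccccc4)[C@H]3C | intermediate
11 | azimine, the diolide of two (2S,3S,6R)-3-hydroxy-2-methylpiperidine-6-hexanoic acid units (CNP0219883.1) | C[C@@H]1N[C@@H]2CCCCCC(=O)O[C@H]3CC[C@@H](CCCCCC(=O)O[C@H]1CC2)N[C@H]3C | target

**Step count**
Total step count: 5. Step 2 is counted as one step: one reaction and one isolation, the hydrogenation product being isolated directly as its resolving salt.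
Longest linear sequence: 5 (1 + 2 → 4 → 6 → 7 → 10 → 11).

**Steps most likely to fail**

Step 1. The radical may also attack C4, alkylate twice, or the electron-rich pyridinol may be oxidised, so the yield of the C6 isomer is uncertain. The fallback sets out from 1 and fixes the position first. Iodination (iodine, Na2CO3, water, rt) goes para to the hydroxyl and gives 6-iodo-2-methylpyridin-3-ol F1. A nickel-catalysed reductive cross-electrophile coupling of F1 with 6-bromohexanenitrile (NiBr2·3H2O, bathophenanthroline, Mn powder, DMF, 40 °C) follows. In it the 5-cyanopentyl radical formed from the bromide is captured by the pyridylnickel species, so the bond is still made by a radical but only at C6; the product is 6-(5-hydroxy-6-methylpyridin-2-yl)hexanenitrile F2. Hydrolysis (6 M aq HCl, reflux, then pH 5) returns to the route at 4.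

Step 2. The hydrogenation itself is reliable, apart from some C–O hydrogenolysis. The risk is that no camphorsulfonate crystallises with useful enrichment. The fallback sets out from 5, the crude racemate. Schotten–Baumann protection (CbzCl, aq NaOH/THF) gives the racemic all-cis N-benzyloxycarbonyl azimic acid F3. A lipase-catalysed kinetic resolution follows (Burkholderia cepacia lipase or CAL-B, vinyl acetate, MTBE, 30 °C, stopped near 50% conversion). By the Kazlauskas rule it acetylates the (5R) carbinol of the unwanted enantiomer, because the larger neighbour of the carbinol carries the methyl group and the carbamate nitrogen. The unreacted (5S) alcohol is separated from the acetate by chromatography; it is compound 7, where the route is rejoined.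

Step 4. Linear oligomers or larger rings may outweigh the cyclic dimer. The fallback sets out from 7 and builds the dimer stepwise, so that the ring closure is unimolecular.
- One portion of 7 is esterified with 2-(trimethylsilyl)ethanol (5 equiv, DCC, DMAP cat., CH2Cl2; the primary alcohol in excess outruns the ring hydroxyl) to give the 2-(trimethylsilyl)ethyl ester F4.
- A second portion is silylated at both oxygens (TBSCl, imidazole, DMF) to the silyl ether silyl ester F5. Its silyl ester is cleaved in the same flask (K2CO3, MeOH/H2O) to leave the O-silylated acid F6.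
- Yamaguchi esterification of F6 with the hydroxyl of F4 (2,4,6-trichlorobenzoyl chloride, Et3N, DMAP, toluene) gives the protected open-chain dimer F7.
- TBAF in THF removes both silicon-based groups and frees the seco hydroxy acid F8.
- Yamaguchi macrolactonisation of F8 at 1 mM closes the 22-membered ring and returns to the route at 10.

**Further compounds**
F1 | step 1 | 6-iodo-2-methylpyridin-3-ol | Cc1nc(I)ccc1O
F2 | step 1 | 6-(5-hydroxy-6-methylpyridin-2-yl)hexanenitrile | Cc1nc(CCCCCC#N)ccc1O
F3 | step 2 | racemic all-cis 6-[1-(benzyloxycarbonyl)-5-hydroxy-6-methylpiperidin-2-yl]hexanoic acid (both enantiomers written) | C[C@@H]1N(C(=O)OCc2ccccc2)[C@H](CCCCCC(=O)O)CC[C@@H]1O.C[C@H]1N(C(=O)OCc2ccccc2)[C@@H](CCCCCC(=O)O)CC[C@H]1O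
F4 | step 4 | 2-(trimethylsilyl)ethyl 6-[(2R,5S,6S)-1-(benzyloxycarbonyl)-5-hydroxy-6-methylpiperidin-2-yl]hexanoate | C[C@@H]1N(C(=O)OCc2ccccc2)[C@H](CCCCCC(=O)OCC[Si](C)(C)C)CC[C@@H]1O
F5 | step 4 | tert-butyldimethylsilyl 6-[(2R,5S,6S)-1-(benzyloxycarbonyl)-5-(tert-butyldimethylsilyloxy)-6-methylpiperidin-2-yl]hexanoate | C[C@@H]1N(C(=O)OCc2ccccc2)[C@H](CCCCCC(=O)O[Si](C)(C)C(C)(C)C)CC[C@@H]1O[Si](C)(C)C(C)(C)C
F6 | step 4 | 6-[(2R,5S,6S)-1-(benzyloxycarbonyl)-5-(tert-butyldimethylsilyloxy)-6-methylpiperidin-2-yl]hexanoic acid | C[C@@H]1N(C(=O)OCc2ccccc2)[C@H](CCCCCC(=O)O)CC[C@@H]1O[Si](C)(C)C(C)(C)C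
F7 | step 4 | protected open-chain dimer: acid of F6 esterified with the ring hydroxyl of F4 (silyl ether at one end, 2-(trimethylsilyl)ethyl ester at the other) | C[C@@H]1N(C(=O)OCc2ccccc2)[C@H](CCCCCC(=O)O[C@H]2CC[C@@H](CCCCCC(=O)OCC[Si](C)(C)C)N(C(=O)OCc3ccccc3)[C@H]2C)CC[C@@H]1O[Si](C)(C)C(C)(C)C
F8 | step 4 | seco hydroxy acid of the dimer (one free hydroxyl, one free carboxylic acid, both nitrogens benzyloxycarbonyl-protected) | C[C@@H]1N(C(=O)OCc2ccccc2)[C@H](CCCCCC(=O)O[C@H]2CC[C@@H](CCCCCC(=O)O)N(C(=O)OCc3ccccc3)[C@H]2C)CC[C@@H]1O
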